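## Structural features

The target is a sesterterpenoid on a bicyclo[9.3.1]pentadecane core. A cyclohexane (C1, C2, C15, C14, C13, C12; C1 is the quaternary carbon bearing the carboxyl group) is spanned from C2 to C12 by the nine-carbon bridge C3–C11, so that C1–C12 form a twelve-membered ring. The bridge holds two methyl-bearing trisubstituted Z alkenes (C4=C5, C8=C9); C1 also carries a 4-methylpent-3-enyl chain (C16 onward); C13 is the spiro carbon of an oxirane. Four stereocentres stand in a row (C2, C1, C12, C13). C3 and the carboxyl group lie on one face of the cyclohexane; C11, C16 and the oxirane oxygen lie on the other, so the bridge is attached trans and the oxirane oxygen is anti to the carboxyl group. Fragile elements are the 2,2-disubstituted oxirane (acid, and the nearby carboxyl as internal nucleophile), three electron-rich trisubstituted alkenes and the Z geometry of the ring alkenes. The difficulty is a quaternary stereocentre between two tertiary ones inside a trans-bridged macrocycle, plus oxidation at C13 and at the C1 branch in the presence of more reactive alkenes. The skeleton is a regular head-to-tail pentaprenyl chain in which only C2–C3 and C1–C12 are non-chain bonds; the key step forms exactly these two bonds from the C1=C2 and C12=C13 alkenes and the allylic terminus C3 of an acyclic precursor.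

Atom labels C1–C16 always mean the target numbering, also for the corresponding atoms of intermediates; locants inside systematic names follow nomenclature rules.

## Logic of the disconnections

**30 to 29.** The oxirane is cut at C13–CH2 and C–O, i.e. methylene transfer to a C13 ketone. Any oxidant able to pick the 1,1-disubstituted alkene out of four alkenes would have to be delivered from the C1 carbon branch, which puts oxygen on the wrong face of C13. A carbon nucleophile arriving on that same face gives the required epimer. This removes the oxirane and one stereocentre; the forward step must attack anti to the C11 and C16 arms and tolerate a carboxylate.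

**29 to 25 (through 28, 27, 26).** The acid is traced to a neopentyl alcohol (two standard oxidations). The ketone is traced to the exocyclic methylene through hydroxyl-directed epoxidation and glycol cleavage, because only proximity to the hydroxyl distinguishes this alkene from the trisubstituted ones. The demand is that the hydroxyl reaches no other alkene.

**25 to 24.** The alcohol is masked as a silyl ether for the cyclization.

**24 to 23.** C2–C3 and C1–C12 are cut together. This removes both rings and three stereocentres and leaves an achiral pentaene diphosphate. A hydrocarbon version would leave an unactivated methyl on C1 that no chemical reagent could oxidize selectively, so the oxygen is placed on that carbon before cyclization, as a bulky non-nucleophilic silyl ether. The forward step needs a catalyst that enforces one fold, suppresses other closures and ends by proton loss from the methyl on C13.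

**23 to 21 (through 22).** The diphosphate C–O bond is made from the Z allylic alcohol via its chloride.

**21 to 10 and 18 (through 20, 19).** The chain is cut at C10–C11, between two allylic carbons, as a sulfone carbanion alkylation followed by reductive desulfonylation. This is convergent and separates the two Z alkenes (in 18) from the half that carries the cyclization-critical C1=C2 geometry (in 10). The demand is alkylation at the sulfone carbon and sulfone removal without alkene migration.

**18 to 11 and 15 (through 17, 16, 14, 12).** C8=C9 is cut as a Z-selective olefination of aldehyde 14; C4=C5 comes with its Z geometry from 11. Cuprate methylation of enol phosphates would need the less accessible E enol phosphates for these Z alkenes, so phosphonate olefination is used.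

**10 to 1, 5 and 6 (through 9, 8, 7, 4, 2).** C1=C2 is cut as a Z-selective olefination of aldehyde 4 with the branched phosphonate 7. The ester carbon becomes the carboxyl carbon, and its position cis to C15 decides the C1/C2 relationship in the key step.

## Other disconnections considered

**Alternative 1:** The cut is at C1–C16 and C12–C11, leaving the enone ester A1 (C2 arm in place), a homoprenyl nucleophile and the triflate A2. Forward, 4-methylpent-3-enylmagnesium bromide with CuBr·SMe2 and Me3SiCl would add to C1 of A1 anti to the C2 arm; the lithium enolate released with MeLi would be alkylated at C12 by A2 to give A3.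
- In favour: known reaction types, substrate control of C1 and C12 from one centre. C13 arrives as a ketone with C1 at the ester level; on this point it is better than the chosen plan, which must excise the exocyclic methylene to reach the same ketone.
- Against: it closes no ring; A1 must be made enantioenriched and can racemize through its dienol; a hindered enolate beside a quaternary carbon must be alkylated by an unactivated triflate; a methyl ester on a quaternary carbon must be cleaved late.
- Comparison: more secure in mechanism, but it builds two bonds and two stereocentres and no ring (against two rings and three stereocentres), and arms, core and ring closure each need their own sequence.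

**Alternative 2:** The cut is at C6–C7 of the macrocycle, leaving the bromo sulfone A4. Forward, KN(SiMe3)2 at high dilution would form the C7 carbanion, which displaces the C6 allylic bromide to give A5.
- In favour: carbanion alkylation between an allylic sulfone and an allylic bromide is an established way to close polyprenoid macrocycles with Z alkenes intact. In reliability of the key step it is clearly better than the chosen plan, and equal in preserving the Z alkenes.
- Against: one bond, one ring, no stereocentre; A4 presupposes the complete cyclohexane core (for instance from A3) plus several functional-group changes; the sulfone must be removed reductively beside a Z alkene; a ketal must be put on and taken off.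
- Comparison: same ring, SN2 carbanion chemistry instead of a cation cascade, much poorer step economy.

**Alternative 3:** The cut is at C14–C15, leaving the macrocyclic aldehyde A6 (formyl on C2, isopropenyl on C12). Forward, Me2AlCl would promote a carbonyl-ene closure to A7 with the C13 exocyclic methylene and a C15 hydroxyl.
- In favour: one known step closes the six-membered ring and fixes the alkene position. The C15 hydroxyl of A7 is homoallylic to C13=CH2 and sits on the face where the oxirane oxygen belongs, so a directed epoxidation could make the spiro-oxirane directly and keep the methylene carbon. On the oxirane problem this is better than the chosen plan.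
- Against: A6 already needs the twelve-membered ring and all of C1, C2, C12, with C2 epimerizable beside the aldehyde; the Lewis acid may engage the ring alkenes; the C15 hydroxyl must be removed afterwards beside the oxirane.
- Comparison: known mechanism and a better C13 endgame, against a far longer route to A6.

Key step: step 17

Assumption 1: the one-carbon branch on C1 is carried through the key step as CH2OSi(t-Bu)Me2, a spectator change that leaves the carbon skeletons of precursor and product untouched; the C1=C2 alkene of 23 is then Z by the sequence rules although its geometry is that of the 14E alkene of the parent geranylfarnesyl diphosphate.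

Assumption 2: nucleophiles reach the C13 carbonyl of 29 from the face opposite to the C11 and C16 arms (equatorial attack in the chair that holds the homoprenyl arm axial).

## Route

Step 1
Reactants: 1 geranyl bromide
Product: 2 geranyl phenyl sulfone
Conditions: PhSO2Na, DMF, 25 °C
Reagents that add atoms: sodium benzenesulfinate, [Na+].[O-]S(=O)c1ccccc1
Why: SN2 displacement of the primary allylic bromide by the sulfur of the sulfinate; the sulfonyl group later stabilizes the C11 carbanion and deactivates the neighbouring alkene in step 2.

Step 2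
Reactants: 2 geranyl phenyl sulfone
Product: 4 (4E)-4-methyl-6-(phenylsulfonyl)hex-4-enal, via the epoxy sulfone 3 (not isolated)
Conditions: mCPBA, NaHCO3, CH2Cl2, 0 °C; then H5IO6, THF/H2O, 0 °C
Reagents that add atoms: mCPBA, OOC(=O)c1cccc(Cl)c1
Why: Prilezhaev epoxidation should take the remote trisubstituted alkene because the other is deactivated by the allylic sulfonyl group; periodic acid then opens the oxirane and cleaves the glycol (Malaprade cleavage) to the aldehyde carbon that becomes C2.

Step 3
Reactants: 5 methyl 2-[bis(2,2,2-trifluoroethoxy)phosphoryl]acetate; 6 5-bromo-2-methylpent-2-ene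
Product: 7 methyl 2-[bis(2,2,2-trifluoroethoxy)phosphoryl]-6-methylhept-5-enoate (racemic)
Conditions: KOt-Bu, DMF, 0 °C; then 6, NaI (cat.), 50 °C
Reagents that add atoms: none
Why: malonate-type C-alkylation of the stabilized phosphonoacetate anion by the primary halide (iodide formed in situ, Finkelstein exchange).

Step 4
Reactants: 4 (4E)-4-methyl-6-(phenylsulfonyl)hex-4-enal; 7 branched phosphonate
Product: 8 methyl (2Z,6E)-6-methyl-2-(4-methylpent-3-en-1-yl)-8-(phenylsulfonyl)octa-2,6-dienoate
Conditions: 7, KN(SiMe3)2, 18-crown-6, THF, −78 °C; then 4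
Reagents that add atoms: none
Why: Still–Gennari variant of the Horner–Wadsworth–Emmons olefination; the trifluoroethyl phosphonate should give the Z enoate, i.e. the ester carbon cis to C15 across the new C1=C2 alkene, the geometry that later fixes C1 relative to C2. The sulfone CH2 is too weakly acidic to be deprotonated by the preformed phosphonate anion.

Step 5
Reactants: 8 Z enoate
Product: 9 (2Z,6E)-6-methyl-2-(4-methylpent-3-en-1-yl)-8-(phenylsulfonyl)octa-2,6-dien-1-ol
Conditions: i-Bu2AlH, CH2Cl2, −78 °C
Reagents that add atoms: none
Why: 1,2-reduction of the conjugated ester by the aluminium hydride; sulfone and alkene geometry are not touched.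

Step 6
Reactants: 9 allylic alcohol
Product: 10 tert-butyldimethylsilyl ether of 9
Conditions: t-BuMe2SiCl, imidazole, CH2Cl2, 0 to 25 °C
Reagents that add atoms: tert-butyldimethylsilyl chloride, CC(C)(C)[Si](C)(C)Cl
Why: silylation of the primary allylic alcohol; the silyl ether is a fluoride-labile, non-nucleophilic mask for the future carboxyl carbon and should last through steps 12 to 17.

Step 7
Reactants: 11 nerol
Product: 12 neryl 4-methoxybenzyl ether
Conditions: NaH, 4-MeOC6H4CH2Cl, Bu4NI (cat.), THF/DMF, 0 to 25 °C
Reagents that add atoms: 4-methoxybenzyl chloride, COc1ccc(CCl)cc1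
Why: Williamson ether synthesis; the ether oxygen deactivates the adjacent alkene towards peracid and the group can later be removed oxidatively beside a silyl ether.

Step 8
Reactants: 12 neryl 4-methoxybenzyl ether
Product: 14 (4Z)-6-[(4-methoxybenzyl)oxy]-4-methylhex-4-enal, via the epoxy ether 13 (not isolated)
Conditions: mCPBA, NaHCO3, CH2Cl2, −20 to 0 °C; then H5IO6, THF/H2O, 0 °C
Reagents that add atoms: mCPBA, OOC(=O)c1cccc(Cl)c1
Why: Prilezhaev epoxidation of the more electron-rich terminal alkene followed by periodic acid cleavage; the Z alkene of nerol (the future C4=C5) is carried over unchanged.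

Step 9
Reactants: 14 (4Z)-6-[(4-methoxybenzyl)oxy]-4-methylhex-4-enal; 15 ethyl 2-[bis(2,2,2-trifluoroethoxy)phosphoryl]propanoate
Product: 16 ethyl (2Z,6Z)-8-[(4-methoxybenzyl)oxy]-2,6-dimethylocta-2,6-dienoate
Conditions: 15, KN(SiMe3)2, 18-crown-6, THF, −78 °C; then 14
Reagents that add atoms: none
Why: Still–Gennari olefination should give the Z trisubstituted enoate with the ester carbon (future C10) cis to C7, which is the Z C8=C9 alkene of the target.

Step 10
Reactants: 16 Z,Z ester
Product: 17 (2Z,6Z)-8-[(4-methoxybenzyl)oxy]-2,6-dimethylocta-2,6-dien-1-ol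
Conditions: i-Bu2AlH, CH2Cl2, −78 °C
Reagents that add atoms: none
Why: 1,2-reduction of the conjugated ester to the allylic alcohol without change of alkene geometry.

Step 11
Reactants: 17 Z,Z allylic alcohol
Product: 18 (2Z,6Z)-1-bromo-8-[(4-methoxybenzyl)oxy]-2,6-dimethylocta-2,6-diene
Conditions: NBS, Me2S, CH2Cl2, −30 to 0 °C
Reagents that add atoms: N-bromosuccinimide, BrN1C(=O)CCC1=O
Why: Corey–Kim bromination; bromide displaces the alkoxysulfonium group at the primary carbon (SN2), so no allyl cation forms and position and Z geometry of the alkene should be kept.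

Step 12
Reactants: 10 silyl ether sulfone; 18 Z,Z allylic bromide
Product: 19 4-methoxybenzyl ether of (2Z,6Z,10E,14Z)-15-({[tert-butyl(dimethyl)silyl]oxy}methyl)-3,7,11,19-tetramethyl-9-(phenylsulfonyl)icosa-2,6,10,14,18-pentaen-1-ol (racemic at the sulfone carbon)
Conditions: 10, BuLi, THF/DMPU, −78 °C; then 18
Reagents that add atoms: none
Why: Julia-type alkylation of the α-sulfonyl allyl carbanion at its α-carbon by the primary allylic bromide (SN2) forms C10–C11; the Z alkenes of the electrophile are not involved, and the new centre at C11 is removed in step 13.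

Step 13
Reactants: 19 coupled sulfone
Product: 20 4-methoxybenzyl ether of (2Z,6Z,10E,14Z)-15-({[tert-butyl(dimethyl)silyl]oxy}methyl)-3,7,11,19-tetramethylicosa-2,6,10,14,18-pentaen-1-ol
Conditions: PdCl2(dppp) (cat.), LiBHEt3, THF, 0 °C
Reagents that add atoms: none
Why: reductive desulfonylation; zerovalent palladium formed in situ ionizes the allylic sulfone and hydride should enter at the less substituted terminus C11, leaving the trisubstituted E alkene C12=C13 in place; allylic ethers are not ionized.

Step 14
Reactants: 20 protected pentaene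
Product: 21 (2Z,6Z,10E,14Z)-15-({[tert-butyl(dimethyl)silyl]oxy}methyl)-3,7,11,19-tetramethylicosa-2,6,10,14,18-pentaen-1-ol
Conditions: DDQ, CH2Cl2/pH 7 buffer, 0 °C
Reagents that add atoms: none
Why: oxidative cleavage of the 4-methoxybenzyl ether (hydride abstraction, hydrolysis of the oxocarbenium ion); silyl ether and trisubstituted alkenes are inert under buffered conditions.

Step 15
Reactants: 21 Z allylic alcohol
Product: 22 the corresponding (2Z,6Z,10E,14Z) allylic chloride
Conditions: NCS, Me2S, CH2Cl2, −30 to 0 °C
Reagents that add atoms: N-chlorosuccinimide, ClN1C(=O)CCC1=O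
Why: Corey–Kim chlorination by SN2 at the primary carbon, which should keep the Z geometry of the C4=C5 alkene.

Step 16
Reactants: 22 allylic chloride
Product: 23 (2Z,6Z,10E,14Z)-15-({[tert-butyl(dimethyl)silyl]oxy}methyl)-3,7,11,19-tetramethylicosa-2,6,10,14,18-pentaen-1-yl diphosphate (handled as its ammonium salt)
Conditions: (Bu4N)3HP2O7, MeCN, 25 °C; then NH4+ ion exchange, aq. NH4HCO3
Reagents that add atoms: tris(tetrabutylammonium) hydrogen diphosphate, CCCC[N+](CCCC)(CCCC)CCCC.CCCC[N+](CCCC)(CCCC)CCCC.CCCC[N+](CCCC)(CCCC)CCCC.OP(=O)([O-])OP(=O)([O-])[O-]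
Why: SN2 displacement of the primary allylic chloride by the diphosphate anion, the standard entry to allylic diphosphates; the silyl ether is stable at the near-neutral pH of the ion exchange.

Step 17
Reactants: 23 acyclic diphosphate
Product: 24 bicyclic silyl ether (bicyclo[9.3.1] skeleton, Z alkenes C4=C5 and C8=C9, exocyclic C13=CH2, C1 bearing CH2OSi(t-Bu)Me2 syn to C3 and the 4-methylpent-3-enyl arm anti to C3, C11 anti to C3)
Conditions: engineered class 1 terpene synthase, MgCl2, HEPES buffer pH 7.5, 30 °C, pentane overlay
Reagents that add atoms: none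
Why: Proposed new method: a Mg2+-dependent class 1 terpene synthase ionizes the allylic diphosphate of 23 to the cisoid C3–C5 allyl cation, C2 of the C1=C2 alkene attacks C3 (14-membered closure, exo at the alkene, Markovnikov), the tertiary C1 cation is taken up at C12 by the C12=C13 alkene (six-membered closure, endo), and a base in the pocket removes a proton from the methyl on C13 to leave the exocyclic alkene. The closest known reaction type is the cyclization of geranylgeranyl diphosphate to verticillene-type bicyclo[9.3.1] cations by class 1 synthases, together with the known turnover of Z,Z-configured prenyl diphosphates and of oxygenated farnesyl diphosphate analogues by such enzymes; no catalyst is known for 23, so it has to be found by screening and engineering. C2 and C1 are set together by anti addition across the C1=C2 alkene, whose fixed geometry places C3 and the silyloxymethyl carbon cis. C12 is set by the face of the C12=C13 alkene that the fold presents to C1, and only the fold with C11 anti to C3 gives the trans-bridged product. Absolute configuration comes from the chiral pocket alone, since 23 is achiral. The step needs chemoselectivity against the easy six-membered closure of C3 onto C8=C9 and against early proton loss, hydride shift or oxygen capture at the C1 cation; the substrate helps with preset Z alkenes that enter the ring unchanged, tertiary cation sites at both stages and a bulky silyl ether that cannot act as an internal nucleophile.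

Step 18
Reactants: 24 bicyclic silyl ether
Product: 25 bicyclic neopentyl alcohol (C1 CH2OH, C13=CH2)
Conditions: Bu4NF, THF, 0 to 25 °C
Reagents that add atoms: none
Why: fluoride-induced cleavage of the Si–O bond; alkenes and stereocentres are not affected.

Step 19
Reactants: 25 bicyclic alcohol
Product: 26 epoxy alcohol (spiro-oxirane at C13 with its oxygen syn to the C1 CH2OH group)
Conditions: VO(acac)2 (cat.), t-BuOOH, toluene, 0 to 25 °C
Reagents that add atoms: tert-butyl hydroperoxide, CC(C)(C)OO
Why: hydroxyl-directed epoxidation; the vanadium alkoxide delivers the peroxide oxygen intramolecularly, so only the exocyclic alkene, three bonds from the carbinol carbon, should react and the trisubstituted alkenes are spared. The oxygen enters syn to the hydroxymethyl group, which does not matter because C13 becomes trigonal in step 20.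

Step 20
Reactants: 26 epoxy alcohol
Product: 27 keto alcohol (C13 ketone, C1 CH2OH)
Conditions: H5IO6, THF/H2O, 0 °C
Reagents that add atoms: water, O
Why: periodic acid opens the oxirane to the glycol and cleaves it (Malaprade cleavage) to the C13 ketone and formaldehyde; this stands in for an ozonolysis that the other alkenes would not survive.

Step 21
Reactants: 27 keto alcohol
Product: 28 keto aldehyde (C13 ketone, C1 CHO)
Conditions: Dess–Martin periodinane, NaHCO3, CH2Cl2, 0 to 25 °C
Reagents that add atoms: none
Why: Dess–Martin oxidation of the neopentyl alcohol; the aldehyde has no α-hydrogen and cannot epimerize.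

Step 22
Reactants: 28 keto aldehyde
Product: 29 keto acid (C13 ketone, C1 CO2H)
Conditions: NaClO2, NaH2PO4, 2-methylbut-2-ene, t-BuOH/H2O, 0 to 25 °C
Reagents that add atoms: sodium chlorite, [Na+].[O-]Cl=O
Why: Pinnick oxidation; the added alkene scavenges hypochlorous acid and so protects the alkenes of the substrate.

Step 23
Reactants: 29 keto acid
Product: 30 target epoxy acid CNP0116395.1
Conditions: Me3S+ I−, KN(SiMe3)2, THF/DMSO, −10 to 20 °C (29 added as its potassium salt); pH 6 work-up
Reagents that add atoms: trimethylsulfonium iodide, C[S+](C)C.[I-]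
Why: Corey–Chaykovsky epoxidation; the sulfonium ylide adds irreversibly to the ketone and the alkoxide displaces Me2S. The ylide should approach C13 anti to the C11 and C16 arms, which puts the new CH2 on the face of the carboxyl group and the oxygen on the opposite face, as in 30; the carboxylate is inert to the ylide.

## Compound list

1 | geranyl bromide, (2E)-1-bromo-3,7-dimethylocta-2,6-diene | CC(C)=CCC/C(C)=C/CBr | starting material
2 | geranyl phenyl sulfone | CC(C)=CCC/C(C)=C/CS(=O)(=O)c1ccccc1 | intermediate
3 | {[(2E)-5-(3,3-dimethyloxiran-2-yl)-3-methylpent-2-en-1-yl]sulfonyl}benzene (racemic, not isolated) | CC1(C)OC1CC/C(C)=C/CS(=O)(=O)c1ccccc1 | intermediate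
4 | (4E)-4-methyl-6-(phenylsulfonyl)hex-4-enal | O=CCC/C(C)=C/CS(=O)(=O)c1ccccc1 | intermediate
5 | methyl 2-[bis(2,2,2-trifluoroethoxy)phosphoryl]acetate | COC(=O)CP(=O)(OCC(F)(F)F)OCC(F)(F)F | starting material
6 | 5-bromo-2-methylpent-2-ene | CC(C)=CCCBr | starting material
7 | methyl 2-[bis(2,2,2-trifluoroethoxy)phosphoryl]-6-methylhept-5-enoate (racemic) | COC(=O)C(CCC=C(C)C)P(=O)(OCC(F)(F)F)OCC(F)(F)F | intermediate
8 | methyl (2Z,6E)-6-methyl-2-(4-methylpent-3-en-1-yl)-8-(phenylsulfonyl)octa-2,6-dienoate | COC(=O)/C(CCC=C(C)C)=C\CC/C(C)=C/CS(=O)(=O)c1ccccc1 | intermediate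
9 | (2Z,6E)-6-methyl-2-(4-methylpent-3-en-1-yl)-8-(phenylsulfonyl)octa-2,6-dien-1-ol | OC/C(CCC=C(C)C)=C\CC/C(C)=C/CS(=O)(=O)c1ccccc1 | intermediate
10 | tert-butyldimethylsilyl ether of 9 | CC(C)(C)[Si](C)(C)OC/C(CCC=C(C)C)=C\CC/C(C)=C/CS(=O)(=O)c1ccccc1 | intermediate
11 | nerol, (2Z)-3,7-dimethylocta-2,6-dien-1-ol | CC(C)=CCC/C(C)=C\CO | starting material
12 | neryl 4-methoxybenzyl ether | CC(C)=CCC/C(C)=C\COCc1ccc(OC)cc1 | intermediate
13 | 6,7-epoxide of 12 (racemic, not isolated) | CC1(C)OC1CC/C(C)=C\COCc1ccc(OC)cc1 | intermediate
14 | (4Z)-6-[(4-methoxybenzyl)oxy]-4-methylhex-4-enal | O=CCC/C(C)=C\COCc1ccc(OC)cc1 | intermediate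
15 | ethyl 2-[bis(2,2,2-trifluoroethoxy)phosphoryl]propanoate (racemic) | CCOC(=O)C(C)P(=O)(OCC(F)(F)F)OCC(F)(F)F | starting material
16 | ethyl (2Z,6Z)-8-[(4-methoxybenzyl)oxy]-2,6-dimethylocta-2,6-dienoate | CCOC(=O)/C(C)=C\CC/C(C)=C\COCc1ccc(OC)cc1 | intermediate
17 | (2Z,6Z)-8-[(4-methoxybenzyl)oxy]-2,6-dimethylocta-2,6-dien-1-ol | OC/C(C)=C\CC/C(C)=C\COCc1ccc(OC)cc1 | intermediate
18 | (2Z,6Z)-1-bromo-8-[(4-methoxybenzyl)oxy]-2,6-dimethylocta-2,6-diene | BrC/C(C)=C\CC/C(C)=C\COCc1ccc(OC)cc1 | intermediate
19 | 4-methoxybenzyl ether of (2Z,6Z,10E,14Z)-15-({[tert-butyl(dimethyl)silyl]oxy}methyl)-3,7,11,19-tetramethyl-9-(phenylsulfonyl)icosa-2,6,10,14,18-pentaen-1-ol (racemic at C9 of the chain) | CC(C)(C)[Si](C)(C)OC/C(CCC=C(C)C)=C\CC/C(C)=C/C(C/C(C)=C\CC/C(C)=C\COCc1ccc(OC)cc1)S(=O)(=O)c1ccccc1 | intermediate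
20 | 4-methoxybenzyl ether of 21 | CC(C)(C)[Si](C)(C)OC/C(CCC=C(C)C)=C\CC/C(C)=C/CC/C(C)=C\CC/C(C)=C\COCc1ccc(OC)cc1 | intermediate
21 | (2Z,6Z,10E,14Z)-15-({[tert-butyl(dimethyl)silyl]oxy}methyl)-3,7,11,19-tetramethylicosa-2,6,10,14,18-pentaen-1-ol | CC(C)(C)[Si](C)(C)OC/C(CCC=C(C)C)=C\CC/C(C)=C/CC/C(C)=C\CC/C(C)=C\CO | intermediate
22 | allylic chloride of 21 | CC(C)(C)[Si](C)(C)OC/C(CCC=C(C)C)=C\CC/C(C)=C/CC/C(C)=C\CC/C(C)=C\CCl | intermediate
23 | diphosphate of 21 (precursor of the key step) | CC(C)(C)[Si](C)(C)OC/C(CCC=C(C)C)=C\CC/C(C)=C/CC/C(C)=C\CC/C(C)=C\COP(=O)(O)OP(=O)(O)O | intermediate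
24 | bicyclic silyl ether (product of the key step; C1 CH2OSi(t-Bu)Me2 syn to C3, C16 and C11 anti to C3, C13=CH2) | CC(C)=CCC[C@]1(CO[Si](C)(C)C(C)(C)C)[C@H]2C/C=C(/C)CC/C=C(/C)CC[C@H]1C(=C)CC2 | intermediate
25 | bicyclic alcohol (C1 CH2OH, C13=CH2) | CC(C)=CCC[C@]1(CO)[C@H]2C/C=C(/C)CC/C=C(/C)CC[C@H]1C(=C)CC2 | intermediate
26 | epoxy alcohol (oxirane oxygen syn to CH2OH) | CC(C)=CCC[C@]1(CO)[C@H]2C/C=C(/C)CC/C=C(/C)CC[C@H]1[C@]1(CC2)CO1 | intermediate
27 | keto alcohol (C13 ketone, C1 CH2OH) | CC(C)=CCC[C@]1(CO)[C@H]2C/C=C(/C)CC/C=C(/C)CC[C@H]1C(=O)CC2 | intermediate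
28 | keto aldehyde (C13 ketone, C1 CHO) | CC(C)=CCC[C@]1(C=O)[C@H]2C/C=C(/C)CC/C=C(/C)CC[C@H]1C(=O)CC2 | intermediate
29 | keto acid (C13 ketone, C1 CO2H) | CC(C)=CCC[C@]1(C(=O)O)[C@H]2C/C=C(/C)CC/C=C(/C)CC[C@H]1C(=O)CC2 | intermediate
30 | CNP0116395.1, epoxy acid (C3 and CO2H on one face of the cyclohexane; C11, C16 and the oxirane oxygen on the other) | CC(C)=CCC[C@]1(C(=O)O)[C@H]2C/C=C(/C)CC/C=C(/C)CC[C@H]1[C@@]1(CC2)CO1 | target

## Step count and least certain steps

Total: 23 steps. Longest linear sequence: 17 steps (from 1 through steps 1, 2, 4, 5, 6 and 12 to 23; the branch from 11 is equally long).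

**Step 17 (key step, new enzymatic method).** Most likely failure: the chain folds the wrong way. Either the C3 cation is captured by the nearby C8=C9 alkene in a six-membered closure, or the C1 cation is quenched by proton loss or hydride shift before the second ring forms; no catalyst with the needed fold may be found.

Fallback with known chemistry, setting out from 17 and 6 and returning at 27: 17 is silylated (t-BuMe2SiCl, imidazole) to the bis-ether F1, the 4-methoxybenzyl group is removed with DDQ to give the alcohol F2, and NBS/Me2S gives the bromide F3. The lithium enolate of 3-ethoxycyclohex-2-en-1-one (LiN(i-Pr)2, THF, −78 °C) is alkylated with F3 (Stork–Danheiser alkylation) to the vinylogous ester F4. Addition of 4-MeOC6H4CH2OCH2Li (from the tributylstannane and BuLi) and mild acid hydrolysis give the enone F5, whose enantiomers are separated on a chiral stationary phase. 4-Methylpent-3-enylmagnesium bromide (from 6) with CuBr·SMe2 and Me3SiCl adds to C1 anti to the C2 arm to give the silyl enol ether F6. PhSCH2Cl with ZnBr2 then places C11 on C12 anti to the pseudo-axial oxygenated C1 branch, giving the sulfide F7. Ketalization ((Me3SiOCH2)2, Me3SiOTf, −78 °C) gives the ketal F8 and (NH4)6Mo7O24/H2O2 the sulfone F9. Bu4NF gives the allylic alcohol F10 and NBS/Me2S the bromide F11. KN(SiMe3)2 at high dilution closes the C10–C11 bond by sulfone carbanion alkylation to the macrocyclic sulfone F12. Mg in MeOH removes the sulfonyl group (macrocycle F13), DDQ gives the ketal alcohol F14, and pyridinium tosylate in wet acetone gives 27.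

**Step 23.** Most likely failure: methylene transfer on the wrong face of C13 if the cyclohexanone reacts through the chair with the C11 arm axial, or enolization of the hindered ketone by the basic ylide.

**Step 3.** Most likely failure: sluggish C-alkylation of the weakly nucleophilic trifluoroethyl phosphonate anion by an unactivated bromide, with dialkylation and loss of trifluoroethoxy groups competing.

Fallback, setting out from 6 and returning at 7: the more nucleophilic anion of methyl 2-(diethoxyphosphoryl)acetate (NaH, DMSO) is alkylated with 6 to the diethyl phosphonate F15. Me3SiBr converts it into the bis(trimethylsilyl) phosphonate F16, (COCl)2 with catalytic DMF into the phosphonic dichloride F17, and CF3CH2OH/i-Pr2NEt then gives 7.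

**Step 16.** Most likely failure: allylic transposition or elimination during displacement at the Z allylic chloride, and hydrolysis of the product during ion exchange.

Fallback, setting out from 21 and returning at 23: the alcohol is phosphorylated directly on oxygen with Cl3CCN and bis(triethylammonium) hydrogen phosphate in MeCN, and the diphosphate is taken from the mono-, di- and triphosphate mixture by ion-exchange chromatography. No substitution at carbon occurs and no new compound is needed.

## Further compounds

F1 | step 17 | tert-butyl{[(2Z,6Z)-8-[(4-methoxybenzyl)oxy]-2,6-dimethylocta-2,6-dien-1-yl]oxy}dimethylsilane | CC(C)(C)[Si](C)(C)OC/C(C)=C\CC/C(C)=C\COCc1ccc(OC)cc1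
F2 | step 17 | (2Z,6Z)-8-{[tert-butyl(dimethyl)silyl]oxy}-3,7-dimethylocta-2,6-dien-1-ol | CC(C)(C)[Si](C)(C)OC/C(C)=C\CC/C(C)=C\CO
F3 | step 17 | {[(2Z,6Z)-8-bromo-2,6-dimethylocta-2,6-dien-1-yl]oxy}(tert-butyl)dimethylsilane | CC(C)(C)[Si](C)(C)OC/C(C)=C\CC/C(C)=C\CBr
F4 | step 17 | 6-[(2Z,6Z)-8-{[tert-butyl(dimethyl)silyl]oxy}-3,7-dimethylocta-2,6-dien-1-yl]-3-ethoxycyclohex-2-en-1-one (racemic) | CCOC1=CC(=O)C(CC1)C/C=C(/C)CC/C=C(/C)CO[Si](C)(C)C(C)(C)C
F5 | step 17 | 4-[(2Z,6Z)-8-{[tert-butyl(dimethyl)silyl]oxy}-3,7-dimethylocta-2,6-dien-1-yl]-3-{[(4-methoxybenzyl)oxy]methyl}cyclohex-2-en-1-one (C2 as in 30, after resolution) | O=C1C=C(COCc2ccc(OC)cc2)[C@H](CC1)C/C=C(/C)CC/C=C(/C)CO[Si](C)(C)C(C)(C)C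
F6 | step 17 | trimethylsilyl enol ether of the C1-quaternary cyclohexanone (C1, C2 as in 30) | CC(C)=CCC[C@]1(COCc2ccc(OC)cc2)[C@H](CCC(O[Si](C)(C)C)=C1)C/C=C(/C)CC/C=C(/C)CO[Si](C)(C)C(C)(C)C
F7 | step 17 | cyclohexanone with phenylthiomethyl on C12 (C1, C2, C12 as in 30) | CC(C)=CCC[C@]1(COCc2ccc(OC)cc2)[C@H](CCC(=O)[C@@H]1CSc1ccccc1)C/C=C(/C)CC/C=C(/C)CO[Si](C)(C)C(C)(C)C
F8 | step 17 | ethylene ketal of F7 | CC(C)=CCC[C@]1(COCc2ccc(OC)cc2)[C@H](CCC3(OCCO3)[C@@H]1CSc1ccccc1)C/C=C(/C)CC/C=C(/C)CO[Si](C)(C)C(C)(C)C
F9 | step 17 | phenyl sulfone of F8 | CC(C)=CCC[C@]1(COCc2ccc(OC)cc2)[C@H](CCC3(OCCO3)[C@@H]1CS(=O)(=O)c1ccccc1)C/C=C(/C)CC/C=C(/C)CO[Si](C)(C)C(C)(C)C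
F10 | step 17 | allylic alcohol from F9 (C10 OH) | CC(C)=CCC[C@]1(COCc2ccc(OC)cc2)[C@H](CCC3(OCCO3)[C@@H]1CS(=O)(=O)c1ccccc1)C/C=C(/C)CC/C=C(/C)CO
F11 | step 17 | allylic bromide from F10 (C10 Br) | CC(C)=CCC[C@]1(COCc2ccc(OC)cc2)[C@H](CCC3(OCCO3)[C@@H]1CS(=O)(=O)c1ccccc1)C/C=C(/C)CC/C=C(/C)CBr
F12 | step 17 | macrocyclic sulfone (bicyclo[9.3.1] ketal, PhSO2 on C11, C11 epimers) | CC(C)=CCC[C@]1(COCc3ccc(OC)cc3)[C@H]2C/C=C(/C)CC/C=C(/C)CC(S(=O)(=O)c3ccccc3)[C@H]1C1(OCCO1)CC2
F13 | step 17 | desulfonylated bicyclic ketal 4-methoxybenzyl ether | CC(C)=CCC[C@]1(COCc3ccc(OC)cc3)[C@H]2C/C=C(/C)CC/C=C(/C)CC[C@H]1C1(OCCO1)CC2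
F14 | step 17 | bicyclic ketal alcohol (ethylene ketal of 27) | CC(C)=CCC[C@]1(CO)[C@H]2C/C=C(/C)CC/C=C(/C)CC[C@H]1C1(OCCO1)CC2
F15 | step 3 | methyl 2-(diethoxyphosphoryl)-6-methylhept-5-enoate (racemic) | CCOP(=O)(OCC)C(CCC=C(C)C)C(=O)OC
F16 | step 3 | methyl 2-{bis[(trimethylsilyl)oxy]phosphoryl}-6-methylhept-5-enoate (racemic) | COC(=O)C(CCC=C(C)C)P(=O)(O[Si](C)(C)C)O[Si](C)(C)C
F17 | step 3 | methyl 2-(dichlorophosphoryl)-6-methylhept-5-enoate (racemic) | COC(=O)C(CCC=C(C)C)P(=O)(Cl)Cl
F0 | step 16 | none | none
A1 | alternative 1 | methyl 6-[(2Z)-4-{[tert-butyl(dimethyl)silyl]oxy}-3-methylbut-2-en-1-yl]-3-oxocyclohex-1-ene-1-carboxylate (C2 as in 30) | COC(=O)C1=CC(=O)CC[C@@H]1C/C=C(/C)CO[Si](C)(C)C(C)(C)C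
A2 | alternative 1 | (3Z)-5-[(4-methoxybenzyl)oxy]-3-methylpent-3-en-1-yl trifluoromethanesulfonate | O=S(=O)(OCC/C(C)=C\COCc1ccc(OC)cc1)C(F)(F)F
A3 | alternative 1 | 2,3,3,4-substituted cyclohexanone with both Z arms, methyl ester and homoprenyl chain | CC(C)=CCC[C@]1(C(=O)OC)[C@@H](C/C=C(/C)CO[Si](C)(C)C(C)(C)C)CCC(=O)[C@@H]1CC/C(C)=C\COCc1ccc(OC)cc1
A4 | alternative 2 | seco bromo sulfone (C6 allylic bromide, C7 allylic phenyl sulfone, C13 dioxolane, methyl ester) | CC(C)=CCC[C@]1(C(=O)OC)[C@@H](C/C=C(/C)CBr)CCC2(OCCO2)[C@@H]1CC/C(C)=C\CS(=O)(=O)c1ccccc1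
A5 | alternative 2 | bicyclo[9.3.1] methyl ester with C13 dioxolane and C7 phenylsulfonyl group (C7 epimers) | CC(C)=CCC[C@]1(C(=O)OC)[C@H]2C/C=C(/C)CC(S(=O)(=O)c3ccccc3)/C=C(/C)CC[C@H]1C1(OCCO1)CC2
A6 | alternative 3 | twelve-membered ring methyl ester with formyl group on C2 and isopropenyl group on C12 | CC(C)=CCC[C@]1(C(=O)OC)[C@H](C=O)C/C=C(/C)CC/C=C(/C)CC[C@H]1C(C)=C
A7 | alternative 3 | bicyclo[9.3.1] methyl ester with C13 exocyclic methylene and C15 hydroxyl | CC(C)=CCC[C@]1(C(=O)OC)[C@H]2C/C=C(/C)CC/C=C(/C)CC[C@H]1C(=C)C[C@H]2O
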